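## Retrosynthetic overview
1. The last step removes seven identical O-Boc groups. Boc is the only protecting group and also the trigger for the key step.
2. Each trans-2,3-diaryl-2,3-dihydrobenzofuran is cut at O1–C2 and C2–C3, a [4+1] disconnection. This gives an o-quinone methide and an enantiopure 4-oxybenzyl sulfonium ylide that supplies C2.
3. Each o-quinone methide comes from an aryl Grignard reagent and a symmetric 2,6-bis(BocO)benzaldehyde. Boc shift and elimination dearomatise the ring and differentiate its two equivalent oxygens.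
4. Ring order: the inner dihydrobenzofuran is built first, on 4-bromo-2,6-bis(BocO)benzaldehyde. Its bromide then becomes the nucleophile for the outer ring, which is built on the stilbene aldehyde made by Heck reaction of the same bromo-aldehyde.
5. Purchased materials: 4-bromo-2,6-dimethoxybenzaldehyde, 5-bromoresorcinol, p-cresol, 4-BocO-styrene and isothiocineole.

Abbreviation: BocO = OC(=O)OC(CH3)3.

Assumption: the facial sense of the ylide toward an o-quinone methide follows the steric model in step 9, with the same ylide face as in its aldehyde epoxidations. If it proves opposite, the (1S,4S,5S)-sulfide from (S)-limonene is used and nothing else changes.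

## Route

Step 1
Reactants: 1 4-bromo-2,6-dimethoxybenzaldehyde
Product: 2 4-bromo-2,6-dihydroxybenzaldehyde
Conditions: BBr3 (2.5 equiv), CH2Cl2, −78 → 0 °C; H2O
Reagents that add atoms: none
Why: Lewis-acid aryl methyl ether cleavage, in which BBr3 binds each carbonyl-flanked methoxy oxygen and bromide removes the methyl group by SN2, leaving the aldehyde and aryl bromide intact with no stereocentre involved.

Step 2
Reactants: 2 4-bromo-2,6-dihydroxybenzaldehyde
Product: 3 4-bromo-2,6-bis(BocO)benzaldehyde (C2v-symmetric)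
Conditions: Boc2O (2.3 equiv), i-Pr2NEt, DMAP (cat.), THF, 0 °C → rt
Reagents that add atoms: di-tert-butyl dicarbonate, CC(C)(C)OC(=O)OC(=O)OC(C)(C)C
Why: DMAP-catalysed O-acylation (carbonate formation) caps both equivalent phenols, so each Boc serves as protecting group and as latent leaving group for the key step.

Step 3
Reactants: 3 4-bromo-2,6-bis(BocO)benzaldehyde; 4 tert-butyl 4-vinylphenyl carbonate
Product: 5 (E)-2,6-bis(BocO)-4-[4-(BocO)styryl]benzaldehyde
Conditions: Pd2(dba)3 (1.5 mol %), P(t-Bu)3 (6 mol %), Cy2NMe (1.1 equiv), dioxane, rt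
Reagents that add atoms: none
Why: Mizoroki–Heck reaction, in which the bromide para to the formyl group adds to Pd(0)/P(t-Bu)3 at room temperature, syn insertion and syn β-hydride elimination give the E-alkene, and the hindered amine does not attack the carbonates.

Step 4
Reactants: 6 5-bromoresorcinol
Product: 7 1-bromo-3,5-bis(BocO)benzene
Conditions: Boc2O (2.2 equiv), DMAP (cat.), i-Pr2NEt, CH2Cl2, rt
Reagents that add atoms: di-tert-butyl dicarbonate, CC(C)(C)OC(=O)OC(=O)OC(C)(C)C
Why: DMAP-catalysed O-acylation of both phenols gives a bromide whose tert-butyl carbonates tolerate magnesium insertion at low temperature.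

Step 5
Reactants: 8 p-cresol
Product: 9 tert-butyl 4-methylphenyl carbonate
Conditions: Boc2O (1.05 equiv), DMAP (cat.), CH2Cl2, rt
Reagents that add atoms: di-tert-butyl dicarbonate, CC(C)(C)OC(=O)OC(=O)OC(C)(C)C
Why: DMAP-catalysed O-acylation, where the carbonate also lowers the ring's electron density so the next step brominates the methyl group and not the ring.

Step 6
Reactants: 9 tert-butyl 4-methylphenyl carbonate
Product: 10 4-(bromomethyl)phenyl tert-butyl carbonate
Conditions: NBS (1.0 equiv), AIBN (cat.), PhCF3, 85 °C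
Reagents that add atoms: N-bromosuccinimide, O=C1CCC(=O)N1Br
Why: Wohl–Ziegler benzylic radical bromination, since the only weak C–H bonds are the benzylic ones and the carbonate is inert to the radical chain.

Step 7
Reactants: 10 4-(bromomethyl)phenyl tert-butyl carbonate; 11 (1R,4R,5R)-isothiocineole [(1R,4R,5R)-4,7,7-trimethyl-6-thiabicyclo[3.2.1]octane]
Product: 12 (1R,4R,5R,6R)-6-[4-(BocO)benzyl]-4,7,7-trimethyl-6-thiabicyclo[3.2.1]octan-6-ium triflate (benzyl on the exo lone pair)
Conditions: LiOTf (5 equiv), CH2Cl2/H2O, rt; crystallise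
Reagents that add atoms: lithium triflate, [Li+].[O-]S(=O)(=O)C(F)(F)F
Why: SN2 S-alkylation takes place only at the exo lone pair, because the endo one lies under the three-carbon bridge, so sulfur becomes a single stereocentre, and biphasic exchange of bromide for triflate makes the alkylation irreversible under neutral, Boc-safe conditions.

Step 8
Reactants: 12 sulfonium triflate
Product: 13 isothiocineole 4-(BocO)benzylide (sulfonium ylide of 12), held as a THF solution at −78 °C
Conditions: LiHMDS (1.0 equiv), THF, −78 °C, 15 min; transferred cold by cannula (the solution does not keep, so a fresh batch is drawn from stored 12 just before step 9 and just before step 10)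
Reagents that add atoms: none
Why: Sulfonium ylide formation by acid–base reaction, in which the hindered amide removes the acidic benzylic S–CH2 proton at −78 °C faster than it can attack the aryl carbonate, the configuration at sulfur and at the three ring carbons is untouched, and no new stereocentre is formed.

Step 9
Reactants: 7 1-bromo-3,5-bis(BocO)benzene; 3 4-bromo-2,6-bis(BocO)benzaldehyde; 13 isothiocineole benzylide
Product: 16 (2S,3S)-6-bromo-4-(BocO)-2-[4-(BocO)phenyl]-3-[3,5-bis(BocO)phenyl]-2,3-dihydrobenzofuran, via aryl Grignard reagent 14 (not isolated), via bromo o-quinone methide 15 (not isolated)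
Conditions: 7, Mg, LiCl, THF, 0 °C; add (1.0 equiv) to 3, THF, −78 °C; then 13 (1.2 equiv, THF, −78 °C, by cannula), −78 → 0 °C; H2O
Reagents that add atoms: none
Why: Proposed new method: 1,2-addition of 14 to the aldehyde gives a magnesium alkoxide that takes over one of the two equivalent neighbouring Boc groups, and the freed phenoxide expels tert-butyl carbonate, which dearomatises and desymmetrises the ring to 15; ylide 13 adds to the methide carbon with rearomatisation as driving force and the phenoxide displaces the sulfide in a 5-exo-tet SN2 step (formal [4+1] annulation); C2 is set as S because the ylide reacts in the conformer with its aryl group turned away from the bicycle, on the face remote from the gem-dimethyl group, and is then inverted, and C3 is set as S by the open transition state that keeps the two aryl groups anti (trans ring, any cis isomer removed by chromatography); the closest known reaction types are organometal-triggered o-quinone methide release from O-Boc salicylaldehydes, the trans-selective [4+1] annulation of o-quinone methides with stabilised sulfur ylides, and the asymmetric Corey–Chaykovsky epoxidation with this class of benzylide.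

Step 10
Reactants: 16 bromo-dihydrobenzofuran; 5 stilbene aldehyde; 13 isothiocineole benzylide
Product: 19 hepta-O-Boc derivative of the target (2S,3S,2'S,3'S), via dihydrobenzofuranyl Grignard reagent 17 (not isolated), via styryl o-quinone methide 18 (not isolated)
Conditions: 16, Mg (DIBAL-H-activated), LiCl, THF, 0 °C; add to 5, THF, −78 °C; then 13 (1.3 equiv, THF, −78 °C, by cannula), −78 → 0 °C; H2O
Reagents that add atoms: none
Why: Proposed new method: the same addition, Boc shift, elimination and [4+1] cascade as in step 9, now on the symmetric aldehyde 5; attack at the methide carbon of 18 is the only path that restores aromaticity, so the styryl group is left alone; the existing stereocentres sit meta and remote from the reacting carbon, so the same ylide face (then inversion) and anti-aryl transition state again give (2S,3S), and any minor enantiomer of 16 becomes a separable diastereomer; the closest known reaction types are those named in step 9, together with LiCl-mediated magnesium insertion into O-Boc bromophenols.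

Step 11
Reactants: 19 hepta-O-Boc trimer
Product: 20 target, 5-[(2S,3S)-4-hydroxy-6-{(2S,3S)-4-hydroxy-2-(4-hydroxyphenyl)-6-[(E)-4-hydroxystyryl]-2,3-dihydrobenzofuran-3-yl}-2-(4-hydroxyphenyl)-2,3-dihydrobenzofuran-3-yl]benzene-1,3-diol
Conditions: piperidine (20 equiv), degassed THF, rt → 40 °C, Ar; AcOH, then aqueous wash
Reagents that add atoms: none
Why: Aminolysis of aryl carbonates, in which phenoxide is a good leaving group so piperidine removes all seven Boc groups as its carbamate, without acid or oxidant, leaving the stilbene, both benzylic C–O bonds and all four stereocentres untouched.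

## Compound list
1 | 4-bromo-2,6-dimethoxybenzaldehyde | COc1cc(Br)cc(OC)c1C=O | starting material
2 | 4-bromo-2,6-dihydroxybenzaldehyde | O=Cc1c(O)cc(Br)cc1O | intermediate
3 | 4-bromo-2,6-bis(BocO)benzaldehyde | O=Cc1c(OC(=O)OC(C)(C)C)cc(Br)cc1OC(=O)OC(C)(C)C | intermediate
4 | tert-butyl 4-vinylphenyl carbonate | C=Cc1ccc(OC(=O)OC(C)(C)C)cc1 | starting material
5 | (E)-2,6-bis(BocO)-4-[4-(BocO)styryl]benzaldehyde | O=Cc1c(OC(=O)OC(C)(C)C)cc(/C=C/c2ccc(OC(=O)OC(C)(C)C)cc2)cc1OC(=O)OC(C)(C)C | intermediate
6 | 5-bromoresorcinol | Oc1cc(O)cc(Br)c1 | starting material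
7 | 1-bromo-3,5-bis(BocO)benzene | Brc1cc(OC(=O)OC(C)(C)C)cc(OC(=O)OC(C)(C)C)c1 | intermediate
8 | p-cresol | Cc1ccc(O)cc1 | starting material
9 | tert-butyl 4-methylphenyl carbonate | Cc1ccc(OC(=O)OC(C)(C)C)cc1 | intermediate
10 | 4-(bromomethyl)phenyl tert-butyl carbonate | BrCc1ccc(OC(=O)OC(C)(C)C)cc1 | intermediate
11 | (1R,4R,5R)-isothiocineole | C[C@@H]1CC[C@@H]2C[C@H]1SC2(C)C | starting material
12 | (1R,4R,5R,6R)-6-[4-(BocO)benzyl]-4,7,7-trimethyl-6-thiabicyclo[3.2.1]octan-6-ium triflate | C[C@@H]1CC[C@@H]2C[C@H]1[S@@+](Cc1ccc(OC(=O)OC(C)(C)C)cc1)C2(C)C.[O-]S(=O)(=O)C(F)(F)F | intermediate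
13 | isothiocineole 4-(BocO)benzylide (sulfonium ylide of 12) | C[C@@H]1CC[C@@H]2C[C@H]1[S@@+]([CH-]c1ccc(OC(=O)OC(C)(C)C)cc1)C2(C)C | intermediate
14 | [3,5-bis(BocO)phenyl]magnesium bromide (LiCl complex) | Br[Mg]c1cc(OC(=O)OC(C)(C)C)cc(OC(=O)OC(C)(C)C)c1 | intermediate
15 | (6Z)-3-bromo-5-(BocO)-6-{[3,5-bis(BocO)phenyl]methylidene}cyclohexa-2,4-dien-1-one | O=C1C=C(Br)C=C(OC(=O)OC(C)(C)C)/C1=C/c1cc(OC(=O)OC(C)(C)C)cc(OC(=O)OC(C)(C)C)c1 | intermediate
16 | (2S,3S)-6-bromo-4-(BocO)-2-[4-(BocO)phenyl]-3-[3,5-bis(BocO)phenyl]-2,3-dihydrobenzofuran | Brc1cc(OC(=O)OC(C)(C)C)c2c(c1)O[C@H](c1ccc(OC(=O)OC(C)(C)C)cc1)[C@H]2c1cc(OC(=O)OC(C)(C)C)cc(OC(=O)OC(C)(C)C)c1 | intermediate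
17 | 6-(bromomagnesio) analogue of 16 (LiCl complex) | Br[Mg]c1cc(OC(=O)OC(C)(C)C)c2c(c1)O[C@H](c1ccc(OC(=O)OC(C)(C)C)cc1)[C@H]2c1cc(OC(=O)OC(C)(C)C)cc(OC(=O)OC(C)(C)C)c1 | intermediate
18 | (6Z)-5-(BocO)-3-[(E)-4-(BocO)styryl]-6-{[(2S,3S)-dihydrobenzofuran-6-yl of 16]methylidene}cyclohexa-2,4-dien-1-one | O=C1C=C(/C=C/c2ccc(OC(=O)OC(C)(C)C)cc2)C=C(OC(=O)OC(C)(C)C)/C1=C/c1cc(OC(=O)OC(C)(C)C)c2c(c1)O[C@H](c1ccc(OC(=O)OC(C)(C)C)cc1)[C@H]2c1cc(OC(=O)OC(C)(C)C)cc(OC(=O)OC(C)(C)C)c1 | intermediate
19 | hepta-O-Boc target (all four ring stereocentres S, E-stilbene) | CC(C)(C)OC(=O)Oc1ccc(/C=C/c2cc(OC(=O)OC(C)(C)C)c3c(c2)O[C@H](c2ccc(OC(=O)OC(C)(C)C)cc2)[C@H]3c2cc(OC(=O)OC(C)(C)C)c3c(c2)O[C@H](c2ccc(OC(=O)OC(C)(C)C)cc2)[C@H]3c2cc(OC(=O)OC(C)(C)C)cc(OC(=O)OC(C)(C)C)c2)cc1 | intermediate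
20 | CNP0248228.2 | Oc1ccc(/C=C/c2cc(O)c3c(c2)O[C@H](c2ccc(O)cc2)[C@H]3c2cc(O)c3c(c2)O[C@H](c2ccc(O)cc2)[C@H]3c2cc(O)cc(O)c2)cc1 | target

## Step count and risks
Total steps: 11. Longest linear sequence: 7 (steps 5, 6, 7, 8, 9, 10 and 11, starting from p-cresol).

**Step 9.** The risk is that ylide 13 decays or is acylated before 15 is released, or that residual 14 adds to 15. The fallback runs from 3 to 16 and separates the release of the o-quinone methide from the organometallic step. Grignard 14 is added to 3 as before, and 15 is then intercepted with lithium p-toluenesulfinate in THF/DMPU. This gives the bench-stable racemic sulfone 5-bromo-3-(BocO)-2-{[3,5-bis(BocO)phenyl](tosyl)methyl}phenol F1. F1 is stirred with salt 12 and Cs2CO3 in CH2Cl2 at 0 °C. The one mild base slowly re-eliminates sulfinate to 15 and reversibly forms 13, so both partners meet at low concentration and close to 16.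

**Step 10.** The risk is that magnesium insertion into 16 must spare four carbonates. The fallback runs from 16 to 19 and replaces the organomagnesium with catalytic organoboron chemistry. Miyaura borylation [B2pin2, PdCl2(dppf), KOAc, dioxane, 80 °C] gives the pinacol boronate of 16 F2. Rh(I)/P(t-Bu)3-catalysed 1,2-addition of F2 to aldehyde 5 in DME/H2O at rt gives the neutral diaryl carbinol F3, whose carbinol epimers are irrelevant. F3 is deprotonated with KHMDS at −78 °C to start the Boc shift and elimination to 18, and ylide 13 then traps 18 to give 19.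

**Step 3.** The risk is that the activated carbonates ortho to the formyl group are lost during the Heck reaction. The fallback runs from 16 and 3 to 19 and installs the stilbene last. Grignard 17 is added to bromo-aldehyde 3 in place of 5, giving the bromo o-quinone methide F4. Ylide 13 converts F4 into the hexa-O-Boc bromo bis(dihydrobenzofuran) F5. F5 carries only unactivated carbonates, and its Mizoroki–Heck coupling with 4 gives 19.

## Further compounds
F1 | step 9 | 5-bromo-3-(BocO)-2-{[3,5-bis(BocO)phenyl](tosyl)methyl}phenol (racemic) | Cc1ccc(cc1)S(=O)(=O)C(c1cc(OC(=O)OC(C)(C)C)cc(OC(=O)OC(C)(C)C)c1)c1c(O)cc(Br)cc1OC(=O)OC(C)(C)C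
F2 | step 10 | 6-(pinacolboryl) analogue of 16, (2S,3S) | CC1(C)OB(OC1(C)C)c1cc(OC(=O)OC(C)(C)C)c2c(c1)O[C@H](c1ccc(OC(=O)OC(C)(C)C)cc1)[C@H]2c1cc(OC(=O)OC(C)(C)C)cc(OC(=O)OC(C)(C)C)c1
F3 | step 10 | {2,6-bis(BocO)-4-[(E)-4-(BocO)styryl]phenyl}[(2S,3S)-dihydrobenzofuran-6-yl of 16]methanol (carbinol epimers) | OC(c1c(OC(=O)OC(C)(C)C)cc(/C=C/c2ccc(OC(=O)OC(C)(C)C)cc2)cc1OC(=O)OC(C)(C)C)c1cc(OC(=O)OC(C)(C)C)c2c(c1)O[C@H](c1ccc(OC(=O)OC(C)(C)C)cc1)[C@H]2c1cc(OC(=O)OC(C)(C)C)cc(OC(=O)OC(C)(C)C)c1
F4 | step 3 | (6Z)-3-bromo-5-(BocO)-6-{[(2S,3S)-dihydrobenzofuran-6-yl of 16]methylidene}cyclohexa-2,4-dien-1-one | O=C1C=C(Br)C=C(OC(=O)OC(C)(C)C)/C1=C/c1cc(OC(=O)OC(C)(C)C)c2c(c1)O[C@H](c1ccc(OC(=O)OC(C)(C)C)cc1)[C@H]2c1cc(OC(=O)OC(C)(C)C)cc(OC(=O)OC(C)(C)C)c1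
F5 | step 3 | hexa-O-Boc (2S,3S,2'S,3'S)-6-bromo bis(dihydrobenzofuran) (19 with Br in place of the styryl group) | Brc1cc(OC(=O)OC(C)(C)C)c2c(c1)O[C@H](c1ccc(OC(=O)OC(C)(C)C)cc1)[C@H]2c1cc(OC(=O)OC(C)(C)C)c2c(c1)O[C@H](c1ccc(OC(=O)OC(C)(C)C)cc1)[C@H]2c1cc(OC(=O)OC(C)(C)C)cc(OC(=O)OC(C)(C)C)c1
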